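The racemization catalyst turns each hand of the substrate into the other while the single-handed coupling partner consumes both (a dynamic kinetic resolution), so you can follow one substrate molecule and ask at each fork where it ends.

the same everywhere: racemization catalyst 0.15 mol%; added ligand 0.54 mM
- ash: left-handed substrate 0.17 M; right-handed substrate 0.17 M; coupling partner 2.2 equiv; run made earlier
- larch: left-handed substrate 0.38 M; right-handed substrate 0.38 M; coupling partner 2.2 equiv; run made earlier
- flask: left-handed substrate 0.25 M; right-handed substrate 0.25 M; coupling partner 2.20 equiv; time 6.0 d

- ash (time / d: left-handed product / %, right-handed product / %): 0.500: 51, 3; 0.833: 64, 1; 1.04: 64, 0; 1.67: 78, 2; 2.50: 85, 2; 4.00: 90, 4; 6.00: 93, 3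
- larch (time / d: left-handed product / %, right-handed product / %): 0.500: 71, 2; 0.833: 80, 1; 1.04: 83, 2; 1.67: 90, 1; 2.50: 95, 4; 4.00: 97, 1; 6.00: 96, 3

(standard deviation of a reading: 1.5 percentage points)

- left-handed product and right-handed product together, in percent of the left-handed substrate and right-handed substrate charged together, at 6.0 d
- excess of left-handed product over right-handed product in the product at 6.0 d
- whether the exchange between left-handed substrate and right-handed substrate keeps pace with the reaction: how far the product's excess at 6.0 d gets from its value without exchange to its value with instant exchange (above 80 % keeps pace, below 20 % hardly takes part, else lags behind)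

- coupling partner is single-handed; left-handed substrate and right-handed substrate are mirror images of each other, charged as a racemate, each of them at the stated concentration
- an excess is below zero if the other one leads
- the handed part of coupling partner does not stay in what it makes, so the products of the two hands are mirror images too

The left-handed product reaches 93 % in ash and 96 % in larch, so most right-handed substrate crossed over before it coupled. From 2.50 d on, right-handed product makes up 3.25 % of the product in ash and 2.70 % in larch. Their mean, 2.98 %, is my reading of the leak share λ, the chance that one substrate molecule, followed to its end as product, ends as right-handed product.

The excess is then 1 − 2λ, which gives 94.0 %. Without exchange left-handed product stops at half of the substrate charged, and ash ends 43 percentage points beyond that, so I commit to keeps pace, as a judgement from these readings and not as a reckoned share of the way. Interpolating the final totals of ash and larch by concentration gives me 97.1 % for the yield.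

The weak link is λ: the right-handed readings behind it lie between 1 % and 4 %, with a scatter of 1.5 points. But the two runs differ by less than that scatter, so pooling their readings is fair, and my excess carries about 1.2 points.

The forecast, from the same runs, gives 97.5 %, 94.5 % and keeps pace, a little above my two numbers, and says “Right-handed product leaks slowly”.

The flask gives 98.0 % and 95.6 %, and it keeps pace, getting 97 % of the way.

    coupling partner ⇌ dormant form (K = 0.360, k = 0.270 h⁻¹)
    left-handed substrate + racemization catalyst ⇌ right-handed substrate + racemization catalyst, rate k2*[racemization catalyst]*[left-handed substrate] forward; the back reaction follows from the equilibrium constant (k = 810 M⁻¹ h⁻¹)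
    racemization catalyst + added ligand ⇌ idle complex (K = 2900 M⁻¹, k = 39000 M⁻¹ h⁻¹)
    coupling partner + right-handed substrate → right-handed product (k = 0.0110 M⁻¹ h⁻¹)
    coupling partner + left-handed substrate → left-handed product (k = 0.690 M⁻¹ h⁻¹)

In this flask the free racemization catalyst, 49.6 % of its charge, gives right-handed substrate an exchange rate of 0.151 h⁻¹, faster than its coupling rate of 0.00605 h⁻¹ at the charged coupling partner. The flask's excess puts λ at 2.22 %, against 2.98 % read from the runs, and in a neighbour flask charged with 8.80 equiv of coupling partner, where that coupling rate at the charge is 0.0242 h⁻¹, λ stands at 5.99 %.

The data are calculated for substances that don't exist; noise was put on by code.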